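**Assumption:** the bis(oxazoline) ligand is used as the enantiomer that directs the carbenoid to the alkene face leading to 7.

## Structural features

The target is the methyl ester of a C20 oxylipin. Its cyclopentane (ring carbons C13–C17, numbered from the ester carbon C1) carries a cis-fused oxirane on C14/C15, a (1S)-1-chloropropyl arm (C18–C20) on C17, and on C13 a chain with three skipped (Z)-alkenes (C11=C12, C8=C9, C5=C6) ending in the ester. Five stereocentres are contiguous: C13, C14, C15 and C17 in the ring and C18 just outside it. The two carbon arms on C13 and C17 are trans, and the oxirane oxygen lies on the face of the C17 arm, anti to the C13 chain. The oxirane is sensitive to acid and nucleophiles and, while C12 is a carbonyl group, to β-elimination through a C13 enolate. The secondary chloride can eliminate or be displaced from inside by a C13 enolate (three-membered ring closure), and the skipped triene isomerises and autoxidises. The chain is routine; the real difficulty is to tie the exocyclic centre C18 to the ring centres and to place the oxirane on the face syn to the C17 arm. The key step exploits that C18 sits two bonds from C13, while C12 and C14 flank C13 as an ester/ketone pair. A bond C13–C18 that the target does not contain turns C13, C17 and C18 into a cyclopropane fused to a cyclopentanone, and C12–C20 unfolds into one unbranched β-keto ester chain with a (Z)-alkene at C17=C18. Chloride later cuts the extra bond at C18 with inversion, so the alkene geometry becomes the C17/C18 relationship.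

## Logic of the disconnections

25 to 24. No skeletal bond is cut; the three (Z) double bonds C5=C6, C8=C9 and C11=C12 are traced back to triple bonds. A skipped triene would not survive enolate, acid or fluoride steps, whereas alkynes are inert placeholders. Three geometry problems become one operation. The forward step must be a syn semihydrogenation that stops at the alkene and leaves oxirane and C18–Cl alone.

24 to 17 and 22. The C10–C11 bond (sp3–sp) is cut. This is the junction between the stereochemically dense ring and an achiral chain, and a copper acetylide substitutes a propargylic halide there. The molecule falls into two ten-carbon halves. The coupling must go by direct substitution, not with propargyl–allenyl shift, under a base mild enough for oxirane, chloride and the skipped diyne.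

22 to 21 to 18 and 19. Bromine is exchanged for hydroxyl, then C6–C7 is cut by the same acetylide coupling. Both pieces are commercial. The acetylide must alkylate at carbon in the presence of a free hydroxyl and an ester.

17 to 15 (through 16). The C15–O bond of the oxirane is cut. The oxirane is formed only after C12 has become an alkyne, so no enolisable carbonyl is ever β to it. The oxirane is replaced by a silyl ether on O14 and a sulfonate on C15. Closure is an intramolecular displacement with inversion at C15, so O14 must lie on the lower face, trans to the leaving group.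

15 to 14 to 13. The C11–C12 bond is cut (one-carbon homologation of an aldehyde), then C12 is taken back to the ester left by the key step. C11 comes from a reagent. The homologation must tolerate an enolisable aldehyde with a β-silyloxy group and a chloride in reach of the enolate, and the hydride reduction must stop at the aldehyde.

13 to 12 to 11. The O14–Si and O15–S bonds are cut. The two hydroxyls of a trans-diol must be given different roles, O15 leaving group and O14 nucleophile. The forward sulfonylation must choose O15.

11 to 10. The C14–H bond is cut. The C14 ketone is what the key step leaves, and a hydroxyl on C15 can deliver hydride to its own face, which gives the trans-diol. The medium must be acidic so that no C13 enolate recloses the cyclopropane onto C18–Cl.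

10 to 9. The C18–Cl bond is cut and C13–C18 is reconnected. Chlorine γ to both a ketone and an ester is the retron of a homoconjugate addition. The exocyclic stereocentre C18 becomes a ring atom whose configuration follows from alkene geometry, and C13 becomes a quaternary bridgehead. Chloride must attack C18 with clean inversion and break C13–C18, not C13–C17.

9 to 7 (through 8). The C15–O bond is cut. C15 is the only enolisable position of 7, and the bicycle has one open face. The oxidant must come from the face away from the cyclopropane.

7 to 6. The bonds C13–C17 and C13–C18 are cut. Two rings and three stereocentres collapse into an acyclic diazo keto ester with one (Z)-alkene. The forward step must select one alkene face and transfer the alkene geometry without loss.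

6 to 5 to 3 and 2, and 2 to 1. The diazo group is removed, then C15–C16 is cut (γ-alkylation of a β-keto ester dianion), then C–Br is exchanged for C–OH. All pieces are commercial. The alkylation must occur at the γ-carbon and keep the (Z) geometry of the allylic halide.

## Other disconnections considered

**Alternative 1:** The cut is the ring bond C14–C15. SmI2 would reduce both aldehyde groups of the acyclic 1,5-dialdehyde A1 to ketyls that couple on samarium, closing the cyclopentane as the cis-diol A2 with both hydroxyls anti to the C13 substituent.
- In its favour: both ring oxygens arrive in one step on the face of the later oxirane. A cis-diol can be taken to the oxirane by the orthoester/acyloxonium–halide protocol, in which either carbon may be attacked because both paths end in the same oxirane. On this point the alternative is better than the chosen plan, which must tell the two hydroxyls of 11 apart (step 8). It also needs no chiral catalyst, which is equal or better provided A1 is enantiopure.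
- Against it here: A1 already holds C13, C17 and C18, three contiguous centres that must be set by acyclic stereocontrol. C13 is α to an aldehyde, so epimerisation or aldol condensation threatens before the coupling. C18 arrives as a silyl ether and must be exchanged for chloride with inversion next to a branched centre, where elimination competes. Silyl and p-methoxybenzyl groups add steps.
- Comparison: structurally, the chosen plan derives C18 from alkene geometry through two stereospecific events, whereas here C18 is an independent problem. Mechanistically, a one-electron ketyl coupling under chelate control stands against a two-electron carbenoid addition under catalyst control. In step count, the preparation of A1 is judged to cost about as much as the chosen route up to 15, so the alternative is longer overall.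

**Alternative 2:** The cut is a C15–O bond to a carboxyl oxygen of C18, a lactone bond that the target lacks. The C2-symmetric keto diester A3 would be taken to the diacid A4 by triflation of its enolate (both α positions are equivalent), reductive removal of the triflate and saponification. Iodine would then add to the face away from the homoallylic C17 carboxylate, which attacks C15 to give the bridged iodolactone A5.
- In its favour: symmetry removes any regiochemical question in the enolisation. The tether puts oxygen on the face of the C17 arm, which is the oxirane face, and at the same time distinguishes the two carboxyl groups. Later alcoholysis of A5 frees an alkoxide trans to iodine that closes the oxirane, and attack at C14 instead of C15 would converge on the same oxirane. For the oxirane this is more secure than the chosen plan, which relies on a face-selective hydroxylation, a directed reduction and a regioselective sulfonylation.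
- Against it here: both arms must be grown from carboxyl groups. C18 has to be turned from a carboxyl carbon into a chlorine-bearing stereocentre by addition or reduction under Felkin-type or reagent control, followed by chlorination with inversion, which is weaker control than the stereospecific cyclopropane route. A3 must be resolved or made asymmetrically. A5 is strained and its iodide is prone to elimination.
- Comparison: mechanistically the anti addition is as dependable as the cyclopropanation (equal). In step economy the ring is reached quickly, but redox and homologation work on two carboxyl groups is expected to make the total a few steps longer.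

**Alternative 3:** The cut is C13–C14, made by ring contraction. Birch reduction of the aromatic acid A6, enol ether hydrolysis, tert-butyl ester formation and diazo transfer would give the diazo enone A7. Photolysis in methanol expels N2, the vinyl carbon C14 shifts from C12 to C13, and methanol traps the ketene as the C12 methyl ester, giving the trans diester A8.
- In its favour: a very cheap aromatic start. The two carboxyl groups are born as different esters, so no desymmetrisation is needed (equal to alternative 2 on this point). The C14=C15 alkene is in place and the trans relation follows from equilibration at C13. Access to the ring is about as short as in the chosen plan (equal).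
- Against it here: C17 of A7 is formed without control, so a resolution or an asymmetric step must be added. The oxirane would have to be delivered by a peracid anti to the allylic C13 ester and syn to the C17 ester without a tether, a small steric bias that is weaker than in alternative 2 or the chosen plan. Diazo transfer to the α′ position of an enone needs prior activation, and the photochemical step is awkward on scale. C18 again has to be built from a carboxyl group.
- Comparison: the 1,2-shift is mechanistically dependable, but it builds one ring and one controlled stereocentre, against two rings and three stereocentres in the cyclopropanation. The remaining work (C18, oxirane face, both chains) is longer.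

Key step: step 4

## Route

Step 1
Reactants: 1 (Z)-pent-2-en-1-ol
Product: 2 (Z)-1-bromopent-2-ene
Conditions: PBr3 (0.4 equiv), pyridine (cat.), Et2O, −20 to 0 °C
Reagents that add atoms: phosphorus tribromide, BrP(Br)Br
Why: Bromide displaces the phosphite ester at the primary allylic carbon (SN2); the low temperature suppresses allylic transposition and Z to E isomerisation, so the geometry that later defines C18 is kept.

Step 2
Reactants: 3 methyl acetoacetate; 2 (Z)-1-bromopent-2-ene
Product: 5 methyl (6Z)-3-oxonon-6-enoate, via sodium lithium dianion 4 (not isolated)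
Conditions: NaH, THF, 0 °C; n-BuLi, 0 °C; then 2, 0 °C to rt; 1 M HCl
Reagents that add atoms: none
Why: Dianion alkylation of a β-keto ester: the γ-carbanion (C15), formed last, is the more nucleophilic site and attacks the primary allylic bromide at C16 by SN2 without allylic shift, forming C15–C16 and keeping the (Z)-alkene.

Step 3
Reactants: 5 methyl (6Z)-3-oxonon-6-enoate
Product: 6 methyl (6Z)-2-diazo-3-oxonon-6-enoate
Conditions: 4-acetamidobenzenesulfonyl azide, Et3N, MeCN, 0 °C to rt
Reagents that add atoms: 4-acetamidobenzenesulfonyl azide, CC(=O)Nc1ccc(cc1)S(=O)(=O)N=[N+]=[N-]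
Why: Regitz diazo transfer to the doubly activated methylene C13; the triazene adduct of the enolate fragments to the diazo compound and the sulfonamide, and the alkene is not touched.

Step 4
Reactants: 6 methyl (6Z)-2-diazo-3-oxonon-6-enoate
Product: 7 methyl (1S,5S,6R)-6-ethyl-2-oxobicyclo[3.1.0]hexane-1-carboxylate (ethyl endo)
Conditions: (CuOTf)2·C6H6 (5 mol %), the appropriate enantiomer of 2,2′-(propane-2,2-diyl)bis(4-tert-butyl-4,5-dihydrooxazole) (12 mol %), CH2Cl2, rt, slow addition of 6
Reagents that add atoms: none
Why: The copper complex takes N2 from the diazo group and gives an electrophilic copper carbenoid at C13, which adds to the tethered C17=C18 alkene in a concerted, asynchronous [2+1] addition. The closest known reaction type is the copper- or rhodium-catalysed intramolecular cyclopropanation of α-diazo-β-keto esters that carry a γ,δ-alkene, run with bis(oxazoline) ligands. The cyclopentanone closes through C13–C17 in a 5-exo mode with respect to the alkene (tether C14–C15–C16), and the cyclopropane closes in the same event through C13–C18 as the three-membered ring of the carbene addition, so the fusion can only be cis. C13 and C17 are thus fixed relative to each other by the bicyclo[3.1.0] geometry, and C18 is fixed by stereospecific transfer of the (Z)-alkene geometry, which places the ethyl group endo, cis to C16. The only free variable is the alkene face, and it is set by the C2-symmetric ligand, whose tert-butyl groups block two diagonal quadrants around the carbenoid. The step needs chemoselectivity over C–H insertion, Wolff rearrangement and carbene dimerisation; the short tether, the slow-to-rearrange acceptor/acceptor carbenoid and slow addition of 6 should secure it. Copper does not isomerise the alkene, so the (Z) geometry of 6 is carried into 7 intact.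

Step 5
Reactants: 7 methyl (1S,5S,6R)-6-ethyl-2-oxobicyclo[3.1.0]hexane-1-carboxylate
Product: 9 methyl (1S,3R,5S,6R)-6-ethyl-3-hydroxy-2-oxobicyclo[3.1.0]hexane-1-carboxylate, via potassium enolate 8 (not isolated)
Conditions: KN(SiMe3)2, THF, −78 °C; 2-(phenylsulfonyl)-3-phenyloxaziridine, −78 °C; AcOH
Reagents that add atoms: 2-(phenylsulfonyl)-3-phenyloxaziridine, O=S(=O)(c1ccccc1)N1OC1c1ccccc1
Why: Enolate oxidation with an N-sulfonyloxaziridine: C13 is quaternary, so the ketone can enolise only towards C15. The endo ethyl group lies under the five-membered ring, so oxygen is delivered to the face away from the cyclopropane and C15–OH ends up trans to it.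

Step 6
Reactants: 9 methyl (1S,3R,5S,6R)-6-ethyl-3-hydroxy-2-oxobicyclo[3.1.0]hexane-1-carboxylate
Product: 10 methyl (1S,3R,5R)-5-[(1S)-1-chloropropyl]-3-hydroxy-2-oxocyclopentane-1-carboxylate
Conditions: HCl (4 M in 1,4-dioxane), Et4NCl, CH2Cl2, 0 °C to rt
Reagents that add atoms: hydrogen chloride, Cl
Why: Homoconjugate addition to a cyclopropane activated by ketone and ester: chloride attacks C18 from the side opposite C13 (inversion) and breaks C13–C18, the bond that overlaps the ketone π system, which keeps the five-membered ring. The resulting enol tautomerises to the β-keto ester, whose C13 settles trans to the C17 arm; the acid medium gives no enolate that could reclose the ring.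

Step 7
Reactants: 10 methyl (1S,3R,5R)-5-[(1S)-1-chloropropyl]-3-hydroxy-2-oxocyclopentane-1-carboxylate
Product: 11 methyl (1S,2R,3R,5R)-5-[(1S)-1-chloropropyl]-2,3-dihydroxycyclopentane-1-carboxylate
Conditions: Me4NBH(OAc)3, MeCN/AcOH (1:1), −30 to 0 °C; aq. potassium sodium tartrate
Reagents that add atoms: none
Why: Hydroxyl-directed reduction (Evans–Saksena type): O15 exchanges an acetate on boron and the bound hydride is delivered to C14 on the face of O15, so the new hydroxyl is trans to it and on the lower face. The reagent does not reduce the ester or an unbound ketone, and the acidic medium prevents C13 enolate attack on C18–Cl.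

Step 8
Reactants: 11 methyl (1S,2R,3R,5R)-5-[(1S)-1-chloropropyl]-2,3-dihydroxycyclopentane-1-carboxylate
Product: 12 methyl (1S,2R,3R,5R)-5-[(1S)-1-chloropropyl]-2-hydroxy-3-[(4-methylbenzenesulfonyl)oxy]cyclopentane-1-carboxylate
Conditions: TsCl (1.1 equiv), pyridine, CH2Cl2, 0 °C
Reagents that add atoms: 4-methylbenzenesulfonyl chloride, Cc1ccc(cc1)S(Cl)(=O)=O
Why: Sulfonylation under steric control: O15 has the unsubstituted C16 methylene as a neighbour, whereas O14 is flanked by the branched, ester-bearing C13 and by C15 and is hydrogen-bonded to the ester carbonyl, so the bulky sulfonyl chloride should react at O15. No stereocentre changes.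

Step 9
Reactants: 12 methyl (1S,2R,3R,5R)-5-[(1S)-1-chloropropyl]-2-hydroxy-3-[(4-methylbenzenesulfonyl)oxy]cyclopentane-1-carboxylate
Product: 13 methyl (1S,2R,3R,5R)-2-[(tert-butyldimethylsilyl)oxy]-5-[(1S)-1-chloropropyl]-3-[(4-methylbenzenesulfonyl)oxy]cyclopentane-1-carboxylate
Conditions: t-BuMe2SiOTf, 2,6-lutidine, CH2Cl2, −78 to 0 °C
Reagents that add atoms: tert-butyldimethylsilyl trifluoromethanesulfonate, CC(C)(C)[Si](C)(C)OS(=O)(=O)C(F)(F)F
Why: Silylation of the hindered O14 with the silyl triflate and a non-nucleophilic base; masking O14 keeps it from closing the oxirane while C12 is still a carbonyl group, which avoids a β,γ-epoxy aldehyde.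

Step 10
Reactants: 13 methyl (1S,2R,3R,5R)-2-[(tert-butyldimethylsilyl)oxy]-5-[(1S)-1-chloropropyl]-3-[(4-methylbenzenesulfonyl)oxy]cyclopentane-1-carboxylate
Product: 14 (1R,2R,3S,4R)-2-[(tert-butyldimethylsilyl)oxy]-4-[(1S)-1-chloropropyl]-3-formylcyclopentyl 4-methylbenzenesulfonate
Conditions: i-Bu2AlH (1.1 equiv), CH2Cl2, −78 °C; MeOH, aq. potassium sodium tartrate
Reagents that add atoms: none
Why: Partial reduction of a methyl ester: the tetrahedral aluminium hemiacetal is stable at −78 °C and releases the aldehyde only on work-up; sulfonate, silyl ether and alkyl chloride are inert to the hydride at this temperature.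

Step 11
Reactants: 14 (1R,2R,3S,4R)-2-[(tert-butyldimethylsilyl)oxy]-4-[(1S)-1-chloropropyl]-3-formylcyclopentyl 4-methylbenzenesulfonate
Product: 15 (1R,2R,3R,4R)-2-[(tert-butyldimethylsilyl)oxy]-4-[(1S)-1-chloropropyl]-3-ethynylcyclopentyl 4-methylbenzenesulfonate
Conditions: dimethyl (1-diazo-2-oxopropyl)phosphonate, K2CO3, MeOH, 0 °C to rt
Reagents that add atoms: dimethyl (1-diazo-2-oxopropyl)phosphonate, CC(=O)C(=[N+]=[N-])P(=O)(OC)OC
Why: Ohira–Bestmann homologation: methanolysis frees the diazomethylphosphonate anion, which olefinates the aldehyde; loss of N2 and a 1,2-hydrogen shift give the alkyne, with C11 coming from the reagent. C13 is trans to both neighbours, which is its thermodynamic arrangement, so enolisation under the mild base cannot damage it.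

Step 12
Reactants: 15 (1R,2R,3R,4R)-2-[(tert-butyldimethylsilyl)oxy]-4-[(1S)-1-chloropropyl]-3-ethynylcyclopentyl 4-methylbenzenesulfonate
Product: 17 (1R,2R,3R,5S)-3-[(1S)-1-chloropropyl]-2-ethynyl-6-oxabicyclo[3.1.0]hexane, via tetrabutylammonium alkoxide 16 (not isolated)
Conditions: Bu4NF, THF, 0 °C to rt
Reagents that add atoms: none
Why: Fluoride cleaves the O14–Si bond and the alkoxide displaces the trans sulfonate at C15 in a 3-exo-tet SN2 closure with inversion. The oxirane is therefore cis-fused on the lower face, syn to the C17 arm and anti to the alkyne, and no carbonyl group is left that could open it by β-elimination.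

Step 13
Reactants: 18 methyl hex-5-ynoate; 19 4-chlorobut-2-yn-1-ol
Product: 21 methyl 10-hydroxydeca-5,8-diynoate, via 4-iodobut-2-yn-1-ol 20 (not isolated)
Conditions: CuI, NaI, Cs2CO3, DMF, rt
Reagents that add atoms: none
Why: Copper-mediated coupling of a terminal alkyne with a propargylic halide: iodide exchange activates the chloride and the copper acetylide of 18 substitutes at the CH2 carbon (C7) without allenyl shift, forming C6–C7; the free hydroxyl and the ester tolerate the carbonate base.

Step 14
Reactants: 21 methyl 10-hydroxydeca-5,8-diynoate
Product: 22 methyl 10-bromodeca-5,8-diynoate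
Conditions: CBr4, PPh3, CH2Cl2, 0 °C
Reagents that add atoms: carbon tetrabromide, BrC(Br)(Br)Br
Why: Appel bromination of a primary propargylic alcohol under neutral conditions, which spares the base-sensitive skipped diyne.

Step 15
Reactants: 17 (1R,2R,3R,5S)-3-[(1S)-1-chloropropyl]-2-ethynyl-6-oxabicyclo[3.1.0]hexane; 22 methyl 10-bromodeca-5,8-diynoate
Product: 24 methyl 12-[(1R,2R,3R,5S)-3-[(1S)-1-chloropropyl]-6-oxabicyclo[3.1.0]hexan-2-yl]dodeca-5,8,11-triynoate, via methyl 10-iododeca-5,8-diynoate 23 (not isolated)
Conditions: CuI, NaI, Cs2CO3, DMF, rt
Reagents that add atoms: none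
Why: The same copper acetylide/propargylic halide coupling forms C10–C11; carbonate in DMF at room temperature should leave the oxirane and the hindered secondary chloride untouched, and no stereocentre is involved.

Step 16
Reactants: 24 methyl 12-[(1R,2R,3R,5S)-3-[(1S)-1-chloropropyl]-6-oxabicyclo[3.1.0]hexan-2-yl]dodeca-5,8,11-triynoate
Product: 25 methyl (5Z,8Z,11Z)-12-[(1R,2S,3R,5S)-3-[(1S)-1-chloropropyl]-6-oxabicyclo[3.1.0]hexan-2-yl]dodeca-5,8,11-trienoate
Conditions: H2 (1 atm), Pd/CaCO3 poisoned with Pb(OAc)2, quinoline, EtOAc, rt
Reagents that add atoms: none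
Why: Lindlar-type semihydrogenation: syn delivery of hydrogen on the poisoned palladium surface turns each alkyne into a (Z)-alkene and the poisoned catalyst releases the alkene before further reduction; oxirane, ester and alkyl chloride are not reduced under these conditions.

## Compound list

1 | (Z)-pent-2-en-1-ol | CC/C=C\CO | starting material
2 | (Z)-1-bromopent-2-ene | CC/C=C\CBr | intermediate
3 | methyl acetoacetate | CC(=O)CC(=O)OC | starting material
4 | sodium lithium salt of the methyl acetoacetate dianion | [Na+].[Li+].[CH2-]C(=O)[CH-]C(=O)OC | intermediate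
5 | methyl (6Z)-3-oxonon-6-enoate | CC/C=C\CCC(=O)CC(=O)OC | intermediate
6 | methyl (6Z)-2-diazo-3-oxonon-6-enoate | COC(=O)C(=[N+]=[N-])C(=O)CC/C=C\CC | intermediate
7 | methyl (1S,5S,6R)-6-ethyl-2-oxobicyclo[3.1.0]hexane-1-carboxylate (ethyl endo) | CC[C@@H]1[C@@H]2CCC(=O)[C@]12C(=O)OC | intermediate
8 | potassium (1S,5S,6R)-6-ethyl-1-(methoxycarbonyl)bicyclo[3.1.0]hex-2-en-2-olate | CC[C@@H]1[C@@H]2CC=C([O-])[C@]12C(=O)OC.[K+] | intermediate
9 | methyl (1S,3R,5S,6R)-6-ethyl-3-hydroxy-2-oxobicyclo[3.1.0]hexane-1-carboxylate (hydroxyl trans to the cyclopropane) | CC[C@@H]1[C@@H]2C[C@@H](O)C(=O)[C@]12C(=O)OC | intermediate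
10 | methyl (1S,3R,5R)-5-[(1S)-1-chloropropyl]-3-hydroxy-2-oxocyclopentane-1-carboxylate | CC[C@H](Cl)[C@@H]1C[C@@H](O)C(=O)[C@H]1C(=O)OC | intermediate
11 | methyl (1S,2R,3R,5R)-5-[(1S)-1-chloropropyl]-2,3-dihydroxycyclopentane-1-carboxylate (trans-diol) | CC[C@H](Cl)[C@@H]1C[C@@H](O)[C@H](O)[C@H]1C(=O)OC | intermediate
12 | methyl (1S,2R,3R,5R)-5-[(1S)-1-chloropropyl]-2-hydroxy-3-[(4-methylbenzenesulfonyl)oxy]cyclopentane-1-carboxylate | CC[C@H](Cl)[C@@H]1C[C@@H](OS(=O)(=O)c2ccc(C)cc2)[C@H](O)[C@H]1C(=O)OC | intermediate
13 | methyl (1S,2R,3R,5R)-2-[(tert-butyldimethylsilyl)oxy]-5-[(1S)-1-chloropropyl]-3-[(4-methylbenzenesulfonyl)oxy]cyclopentane-1-carboxylate | CC[C@H](Cl)[C@@H]1C[C@@H](OS(=O)(=O)c2ccc(C)cc2)[C@H](O[Si](C)(C)C(C)(C)C)[C@H]1C(=O)OC | intermediate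
14 | (1R,2R,3S,4R)-2-[(tert-butyldimethylsilyl)oxy]-4-[(1S)-1-chloropropyl]-3-formylcyclopentyl 4-methylbenzenesulfonate | CC[C@H](Cl)[C@@H]1C[C@@H](OS(=O)(=O)c2ccc(C)cc2)[C@H](O[Si](C)(C)C(C)(C)C)[C@H]1C=O | intermediate
15 | (1R,2R,3R,4R)-2-[(tert-butyldimethylsilyl)oxy]-4-[(1S)-1-chloropropyl]-3-ethynylcyclopentyl 4-methylbenzenesulfonate | CC[C@H](Cl)[C@@H]1C[C@@H](OS(=O)(=O)c2ccc(C)cc2)[C@H](O[Si](C)(C)C(C)(C)C)[C@H]1C#C | intermediate
16 | tetrabutylammonium (1R,2R,3R,5R)-3-[(1S)-1-chloropropyl]-2-ethynyl-5-[(4-methylbenzenesulfonyl)oxy]cyclopentan-1-olate | CC[C@H](Cl)[C@@H]1C[C@@H](OS(=O)(=O)c2ccc(C)cc2)[C@H]([O-])[C@H]1C#C.CCCC[N+](CCCC)(CCCC)CCCC | intermediate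
17 | (1R,2R,3R,5S)-3-[(1S)-1-chloropropyl]-2-ethynyl-6-oxabicyclo[3.1.0]hexane | CC[C@H](Cl)[C@@H]1C[C@@H]2O[C@@H]2[C@H]1C#C | intermediate
18 | methyl hex-5-ynoate | C#CCCCC(=O)OC | starting material
19 | 4-chlorobut-2-yn-1-ol | OCC#CCCl | starting material
20 | 4-iodobut-2-yn-1-ol | OCC#CCI | intermediate
21 | methyl 10-hydroxydeca-5,8-diynoate | COC(=O)CCCC#CCC#CCO | intermediate
22 | methyl 10-bromodeca-5,8-diynoate | COC(=O)CCCC#CCC#CCBr | intermediate
23 | methyl 10-iododeca-5,8-diynoate | COC(=O)CCCC#CCC#CCI | intermediate
24 | methyl 12-[(1R,2R,3R,5S)-3-[(1S)-1-chloropropyl]-6-oxabicyclo[3.1.0]hexan-2-yl]dodeca-5,8,11-triynoate | CC[C@H](Cl)[C@@H]1C[C@@H]2O[C@@H]2[C@H]1C#CCC#CCC#CCCCC(=O)OC | intermediate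
25 | methyl (5Z,8Z,11Z)-12-[(1R,2S,3R,5S)-3-[(1S)-1-chloropropyl]-6-oxabicyclo[3.1.0]hexan-2-yl]dodeca-5,8,11-trienoate | CC[C@H](Cl)[C@@H]1C[C@@H]2O[C@@H]2[C@H]1/C=C\C/C=C\C/C=C\CCCC(=O)OC | target

## Step count and least certain steps

Total: 16 steps. Longest linear sequence: 14 steps (steps 1 to 12, then 15 and 16); steps 13 and 14 form the two-step side branch.

**Step 4 (key step).** What may go wrong is insufficient discrimination of the two alkene faces: an acceptor/acceptor carbenoid from a methyl keto ester holds the alkene far from the stereodirecting groups of the ligand. Carbene dimerisation also competes if 6 is added too fast. Fallback: from 6, decomposition with achiral Rh2(OAc)4 in CH2Cl2 gives the same bicycle as a racemate, that is 7 together with its mirror image methyl (1R,5R,6S)-6-ethyl-2-oxobicyclo[3.1.0]hexane-1-carboxylate F1. The two are separated by preparative chromatography on a cellulose tris(3,5-dimethylphenylcarbamate) stationary phase, F1 is set aside and the route is rejoined at 7.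

**Step 6.** What may go wrong is slow opening, because chloride is a weak nucleophile towards a secondary cyclopropane carbon, or partial loss of inversion if the acid pushes the opening towards an ion pair; the free hydroxy ketone may also isomerise on long exposure to acid. Fallback: from 9, silylation with t-BuMe2SiOTf and 2,6-lutidine gives methyl (1S,3R,5S,6R)-3-[(tert-butyldimethylsilyl)oxy]-6-ethyl-2-oxobicyclo[3.1.0]hexane-1-carboxylate F2. TiCl4 with Et4NCl in CH2Cl2 at −78 °C chelates the two carbonyl groups and lets chloride open C13–C18 from outside, giving methyl (1S,3R,5R)-3-[(tert-butyldimethylsilyl)oxy]-5-[(1S)-1-chloropropyl]-2-oxocyclopentane-1-carboxylate F3. Aqueous HF in MeCN removes the silyl group and returns to 10.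

**Step 7.** What may go wrong is incomplete facial control: hydride transfer from the boron on O15 meets the ester on the same face at C13, and reduction through the minor C13 epimer or an undirected pathway would erode the trans relationship. Fallback: from 10 directly to 11 by hydrogenation with RuCl2[(S)-BINAP] or its mirror image in CH2Cl2/MeOH under H2 pressure, the hand being chosen to match the substrate. This is the ester-chelated hydrogenation of cyclic β-keto esters with dynamic resolution at the α-carbon, which gives the trans β-hydroxy ester; no new compound is involved.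

**Step 8.** What may go wrong is poor discrimination between the two secondary hydroxyls; sulfonylation at O14 would lead to the oxirane on the wrong face or to elimination towards the ester. Fallback: from 11, LiBH4 in THF reduces the ester to the triol (1R,2R,3R,4R)-4-[(1S)-1-chloropropyl]-3-(hydroxymethyl)cyclopentane-1,2-diol F4. 2,2-Dimethoxypropane with pyridinium 4-methylbenzenesulfonate can bridge only O12 and O14 and gives the six-membered acetonide with free C15 hydroxyl F5. TsCl in pyridine then has a single hydroxyl to react with and gives the acetonide sulfonate F6. Aqueous AcOH frees the diol sulfonate (1R,2R,3R,4R)-4-[(1S)-1-chloropropyl]-2-hydroxy-3-(hydroxymethyl)cyclopentyl 4-methylbenzenesulfonate F7. t-BuMe2SiOTf with 2,6-lutidine gives the bis-silyl ether F8, HF·pyridine in THF at 0 °C removes only the primary silyl group to give the primary alcohol F9, and Dess–Martin periodinane oxidises it to 14, where the route is rejoined.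

**Step 11.** What may go wrong is base-induced loss of material through the aldehyde enolate: β-elimination of the silyloxy group, or three-membered ring closure of C13 onto C18 with loss of chloride. Fallback: from 14, CBr4/PPh3/Zn in CH2Cl2 gives under non-basic conditions the dibromoalkene (1R,2R,3R,4R)-2-[(tert-butyldimethylsilyl)oxy]-4-[(1S)-1-chloropropyl]-3-(2,2-dibromoethenyl)cyclopentyl 4-methylbenzenesulfonate F10. n-BuLi (2 equiv) in THF at −78 °C converts it by bromine–lithium exchange and rearrangement into the lithium acetylide, and protonation at −78 °C returns to 15 (Corey–Fuchs sequence).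

**Step 16.** What may go wrong is over-reduction or incomplete reduction when three alkynes must be reduced at once; the C11≡C12 alkyne next to the ring reacts more slowly than the other two. Fallback: the two chain alkynes are reduced before the coupling. From 21, hydrogenation over the same lead-poisoned Pd/CaCO3 gives methyl (5Z,8Z)-10-hydroxydeca-5,8-dienoate F11, and CBr4/PPh3 gives methyl (5Z,8Z)-10-bromodeca-5,8-dienoate F12. Copper-mediated coupling of F12 with 17 (CuI, Cs2CO3, DMF) gives methyl (5Z,8Z)-12-[(1R,2R,3R,5S)-3-[(1S)-1-chloropropyl]-6-oxabicyclo[3.1.0]hexan-2-yl]dodeca-5,8-dien-11-ynoate F13. Semihydrogenation of its single remaining alkyne leads to 25.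

## Further compounds

F1 | step 4 | methyl (1R,5R,6S)-6-ethyl-2-oxobicyclo[3.1.0]hexane-1-carboxylate | CC[C@H]1[C@H]2CCC(=O)[C@@]12C(=O)OC
F2 | step 6 | methyl (1S,3R,5S,6R)-3-[(tert-butyldimethylsilyl)oxy]-6-ethyl-2-oxobicyclo[3.1.0]hexane-1-carboxylate | CC[C@@H]1[C@@H]2C[C@@H](O[Si](C)(C)C(C)(C)C)C(=O)[C@]12C(=O)OC
F3 | step 6 | methyl (1S,3R,5R)-3-[(tert-butyldimethylsilyl)oxy]-5-[(1S)-1-chloropropyl]-2-oxocyclopentane-1-carboxylate | CC[C@H](Cl)[C@@H]1C[C@@H](O[Si](C)(C)C(C)(C)C)C(=O)[C@H]1C(=O)OC
F0 | step 7 | none | none
F4 | step 8 | (1R,2R,3R,4R)-4-[(1S)-1-chloropropyl]-3-(hydroxymethyl)cyclopentane-1,2-diol | CC[C@H](Cl)[C@@H]1C[C@@H](O)[C@H](O)[C@H]1CO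
F5 | step 8 | acetonide of F4 across O12 and O14 (2,2-dimethyl-1,3-dioxane fused to the cyclopentane, C15 hydroxyl free) | CC[C@H](Cl)[C@@H]1C[C@@H](O)[C@@H]2OC(C)(C)OC[C@@H]12
F6 | step 8 | 4-methylbenzenesulfonate of F5 at O15 | CC[C@H](Cl)[C@@H]1C[C@@H](OS(=O)(=O)c3ccc(C)cc3)[C@@H]2OC(C)(C)OC[C@@H]12
F7 | step 8 | (1R,2R,3R,4R)-4-[(1S)-1-chloropropyl]-2-hydroxy-3-(hydroxymethyl)cyclopentyl 4-methylbenzenesulfonate | CC[C@H](Cl)[C@@H]1C[C@@H](OS(=O)(=O)c2ccc(C)cc2)[C@H](O)[C@H]1CO
F8 | step 8 | (1R,2R,3R,4R)-2-[(tert-butyldimethylsilyl)oxy]-3-{[(tert-butyldimethylsilyl)oxy]methyl}-4-[(1S)-1-chloropropyl]cyclopentyl 4-methylbenzenesulfonate | CC[C@H](Cl)[C@@H]1C[C@@H](OS(=O)(=O)c2ccc(C)cc2)[C@H](O[Si](C)(C)C(C)(C)C)[C@H]1CO[Si](C)(C)C(C)(C)C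
F9 | step 8 | (1R,2R,3R,4R)-2-[(tert-butyldimethylsilyl)oxy]-4-[(1S)-1-chloropropyl]-3-(hydroxymethyl)cyclopentyl 4-methylbenzenesulfonate | CC[C@H](Cl)[C@@H]1C[C@@H](OS(=O)(=O)c2ccc(C)cc2)[C@H](O[Si](C)(C)C(C)(C)C)[C@H]1CO
F10 | step 11 | (1R,2R,3R,4R)-2-[(tert-butyldimethylsilyl)oxy]-4-[(1S)-1-chloropropyl]-3-(2,2-dibromoethenyl)cyclopentyl 4-methylbenzenesulfonate | CC[C@H](Cl)[C@@H]1C[C@@H](OS(=O)(=O)c2ccc(C)cc2)[C@H](O[Si](C)(C)C(C)(C)C)[C@H]1C=C(Br)Br
F11 | step 16 | methyl (5Z,8Z)-10-hydroxydeca-5,8-dienoate | COC(=O)CCC/C=C\C/C=C\CO
F12 | step 16 | methyl (5Z,8Z)-10-bromodeca-5,8-dienoate | COC(=O)CCC/C=C\C/C=C\CBr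
F13 | step 16 | methyl (5Z,8Z)-12-[(1R,2R,3R,5S)-3-[(1S)-1-chloropropyl]-6-oxabicyclo[3.1.0]hexan-2-yl]dodeca-5,8-dien-11-ynoate | CC[C@H](Cl)[C@@H]1C[C@@H]2O[C@@H]2[C@H]1C#CC/C=C\C/C=C\CCCC(=O)OC
A1 | alternative 1 | 3-[1-(tert-butyldimethylsilyloxy)propyl]-2-[(4-methoxybenzyloxy)methyl]pentanedial, configured as in A2 | CC[C@@H](O[Si](C)(C)C(C)(C)C)[C@H](CC=O)[C@H](COCc1ccc(OC)cc1)C=O
A2 | alternative 1 | cis-cyclopentane-1,2-diol with trans arms: (4-methoxybenzyloxy)methyl on C13 and 1-(tert-butyldimethylsilyloxy)propyl on C17, diol anti to the C13 arm | CC[C@@H](O[Si](C)(C)C(C)(C)C)[C@@H]1C[C@H](O)[C@H](O)[C@H]1COCc1ccc(OC)cc1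
A3 | alternative 2 | dimethyl (1R,2R)-4-oxocyclopentane-1,2-dicarboxylate | COC(=O)[C@@H]1CC(=O)C[C@H]1C(=O)OC
A4 | alternative 2 | (1R,2R)-cyclopent-3-ene-1,2-dicarboxylic acid | OC(=O)[C@@H]1CC=C[C@H]1C(=O)O
A5 | alternative 2 | 6-iodo-3-oxo-2-oxabicyclo[2.2.1]heptane-5-carboxylic acid, iodine anti to the lactone oxygen, carboxyl trans to the lactone carbonyl carbon | O=C1O[C@H]2C[C@@H]1[C@H](C(=O)O)[C@@H]2I
A6 | alternative 3 | 3-methoxybenzoic acid | COc1cccc(c1)C(=O)O
A7 | alternative 3 | tert-butyl (1R)-2-diazo-3-oxocyclohex-4-ene-1-carboxylate | CC(C)(C)OC(=O)[C@@H]1CC=CC(=O)C1=[N+]=[N-]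
A8 | alternative 3 | 1-tert-butyl 2-methyl (1R,2R)-cyclopent-3-ene-1,2-dicarboxylate | CC(C)(C)OC(=O)[C@@H]1CC=C[C@H]1C(=O)OC
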